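(The numbers of this flask come from no measurement; no experiment stands behind them.)

Target forms when the first nucleophile captures the intermediate, the second nucleophile competes for that intermediate, and substrate supplies it in a first-order step. Use this to decide which single change to make in the next run.

substrate 0.50 M; first nucleophile 0.350 M; second nucleophile 0.350 M; time 15 min

1. target and crystals together at 15 min, in percent of the substrate charged
2. the change that raises the amount of target and crystals together at 15 min, in percent of the substrate charged most ("none" if none brings more than 2 percentage points) (Thursday's / Tuesday's / Sunday's / Friday's / none)
3. amount of target and crystals together at 15 min, in percent of the substrate charged, after Tuesday's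

- Thursday's: doubling the amount of second nucleophile, all else as stated
- Tuesday's: doubling the dissolution coefficient of step 3, all else as stated
- Sunday's: doubling the solubility in step 3, all else as stated
- Friday's: doubling the amount of first nucleophile, all else as stated

- what is said of target includes crystals
- crystals is a solid; its amount is given per volume of the solution
- run time (flask): 15 min

Count half-lives first. With k₁ = 0.0540 min⁻¹, substrate has a half-life of 12.8 min, so the run spans

n = 1.17 half-lives, and the fraction turned over is F = 55.5 %.

The intermediate has a half-life of 2.3 s by step 4 alone, far shorter than the 13 min of substrate. Treat it as a steady-state species, divided between the two captures as it forms. With k₄ = 51.4 L mol⁻¹ min⁻¹, k₂ = 141 L mol⁻¹ min⁻¹ and the charges taken as standing, the capture share of target, a selectivity written as a fraction, is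

s = k₄c(first) / (k₄c(first) + k₂c(second)) = 26.7 %

R = F × s = 14.8 %, the target reach.

Now test the changes. Friday's raises s to 42.2 %, so R becomes 23.4 %, a gain of 8.6 percentage points. Thursday's lowers s to 15.4 %, so R becomes 8.56 %. Friday's R equals 0.117 M of target, less than the solubility of 0.35 M, so expect no crystals and no effect from Tuesday's or Sunday's. Choose Friday's.

The forecast, holding that “the short-lived intermediate is split by the two nucleophiles”, gave 17.4 %, Friday's and 17.4 %.

The simulation gives 17.4 %, Friday's as the best change at 8.2 points, and 17.4 % after Tuesday's. Thursday's brings −7.9 points, while Tuesday's and Sunday's bring 0 points and 0 points. The ceiling on dissolved target makes no difference.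

    substrate → intermediate (k1 = 0.0540 min⁻¹)
    second nucleophile + intermediate → other capture product (k2 = 141 L mol⁻¹ min⁻¹)
    crystals ⇌ target, rate k3*(cs3 - [target]) while solid is left; crystals form when [target] > cs3 (cs3 = 0.35 M, k3 = 1.66 min⁻¹)
    first nucleophile + intermediate → target (k4 = 51.4 L mol⁻¹ min⁻¹)

In this flask R falls 2.6 points short of the result. The capture of intermediate by second nucleophile is the largest single effect on this flask's yield: with that step taken away, the flask gives 54.9 % against 17.4 %. The wearing away of second nucleophile gives part of this loss back: the run without that wearing away gives 13.7 %. Now read the same flask at 6.0 min: 0.467 half-lives give R = 7.39 %, and the simulation gives 7.93 %.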